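**Retrosynthetic overview**

- The route rests on the six-membered carbocycle C1–C6 of the triol end group, whose hydroxyls on C3, C5 and C6 all sit on one face. The two tertiary C–O bonds (C5–O and C6–O) are made together by one syn addition to a C5=C6 ring alkene, on the face of the free C3 hydroxyl.
- Disconnections, latest first: C11=C12 (Wittig, triol C15 phosphonium salt + ε C25 aldehyde); C11'=C12' (Wittig, ε C15 phosphonium salt + C10 dialdehyde); C7≡C8 to (E)-C7=C8 (hydroalumination) after C8–C9 (Sonogashira with an (E)-enol triflate); C5–O/C6–O (directed osmylation of a ring enyne); C6–C7 (Sonogashira on a ring enol triflate).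
- No ring is formed. The triol ring comes from ketoisophorone (C3 set enzymatically, C5 and C6 in the key step). The ε ring comes from (R)-α-ionone (C6' bought, C3' set by ketone reduction).

Key step: step 6

Remark: positions are cited in carotenoid numbering (C1–C6 triol ring, C7–C15 chain, primed numbers for the ε half); compound names use systematic numbering.
Assumption: (R)-α-ionone is bought as the single enantiomer (fermentation-derived grade), and its C6' hydrogen is exposed only to neutral or weakly basic reagents.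

**Step 1**
Reactants: 1 ketoisophorone (2,6,6-trimethylcyclohex-2-ene-1,4-dione)
Product: 3 (4R,6R)-4-hydroxy-2,2,6-trimethylcyclohexanone (actinol), via (6R)-levodione 2 (not isolated)
Conditions: ene-reductase OYE2, NADP+ (cat.), D-glucose, glucose dehydrogenase, phosphate buffer pH 7, 30 °C; then levodione reductase (Corynebacterium aquaticum), NAD+ (cat.), same pot
Reagents that add atoms: none
Why: Sequential biocatalytic reductions (ene-reductase, then carbonyl reductase): the first enzyme sets (6R) on saturating the ring alkene and the second reduces only the unhindered C4 carbonyl from one face, setting the (4R) carbinol that becomes C3 of the target.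

**Step 2**
Reactants: 3 (4R,6R)-actinol
Product: 4 (4R,6R)-4-[(tert-butyldimethylsilyl)oxy]-2,2,6-trimethylcyclohexanone
Conditions: TBSCl, imidazole, DMF, rt
Reagents that add atoms: tert-butyldimethylsilyl chloride, CC(C)(C)[Si](C)(C)Cl
Why: Standard silylation of the secondary alcohol, which must be masked before enolate chemistry.

**Step 3**
Reactants: 4 silyl ether of actinol
Product: 5 (R)-4-[(tert-butyldimethylsilyl)oxy]-2,6,6-trimethylcyclohex-1-en-1-yl trifluoromethanesulfonate
Conditions: LiN(i-Pr)2, THF, −78 → 0 °C; PhNTf2, −78 °C → rt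
Reagents that add atoms: N-phenylbis(trifluoromethanesulfonimide), O=S(=O)(N(c1ccccc1)S(=O)(=O)C(F)(F)F)C(F)(F)F
Why: Enol triflate formation from a lithium enolate: the ketone has a single α-hydrogen (the other α-carbon is quaternary), so only the tetrasubstituted C5=C6 enolate can form, and the silyloxy group, γ to the carbonyl, cannot eliminate.

**Step 4**
Reactants: 5 ring enol triflate; 6 ethynyltrimethylsilane
Product: 7 (R)-tert-butyldimethyl({3,5,5-trimethyl-4-[(trimethylsilyl)ethynyl]cyclohex-3-en-1-yl}oxy)silane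
Conditions: 6 (1.5 equiv), PdCl2(PPh3)2 (5 mol %), CuI (10 mol %), Et3N, DMF, 50 °C
Reagents that add atoms: none
Why: Sonogashira coupling of a vinyl triflate with a terminal alkyne forms C6–C7 without touching the C3 stereocentre.

**Step 5**
Reactants: 7 silyl-protected enyne
Product: 8 (R)-3,5,5-trimethyl-4-[(trimethylsilyl)ethynyl]cyclohex-3-en-1-ol
Conditions: camphorsulfonic acid (10 mol %), MeOH/CH2Cl2, 0 °C → rt
Reagents that add atoms: none
Why: Acid-catalysed methanolysis cleaves the secondary silyl ether while the alkynyl C–Si bond, labile only to base or fluoride, stays, freeing the C3 hydroxyl that directs the next step.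

**Step 6**
Reactants: 8 ring enynol with free C3 hydroxyl
Product: 10 (1S,2S,4S)-2,6,6-trimethyl-1-[(trimethylsilyl)ethynyl]cyclohexane-1,2,4-triol (all three hydroxyls cis), via osmate ester 9 (not isolated)
Conditions: OsO4 (1.1 equiv), TMEDA (1.2 equiv), CH2Cl2, −78 → −40 °C; then H2NCH2CH2NH2, rt
Reagents that add atoms: osmium tetroxide, O=[Os](=O)(=O)=O (the two hydroxyl oxygens); N,N,N',N'-tetramethylethane-1,2-diamine, CN(C)CCN(C)C (held in 9 only)
Why: The diamine-bound OsO4 adds across C5=C6 in a concerted [3+2] fashion to give the chelated ester 9 of hexavalent osmium, which ethylenediamine cleaves to the cis-diol; the closest known reaction type is the hydrogen-bond-directed dihydroxylation of cyclic allylic and homoallylic alcohols with OsO4 and TMEDA. No ring of the target is closed; the five-membered osmate ring is transient. C5 and C6 are set together: syn addition fixes C5–OH cis to C6–OH, and the face is fixed by C3, whose free hydroxyl hydrogen-bonds to an oxo ligand of the electron-rich OsO4–TMEDA complex. In the half-chair with the C3 hydroxyl equatorial, the pseudoaxial C1 methyl covers the opposite face, so steric and hydrogen-bond control point the same way. The selectivity needed is facial, plus chemoselectivity for the alkene, which is secured because the tetrasubstituted alkene is the more electron-rich π bond and the silyl-capped alkyne reacts far more slowly at low temperature with a stoichiometric reagent.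

**Step 7**
Reactants: 10 silylalkynyl triol
Product: 11 (1S,2S,4S)-1-ethynyl-2,6,6-trimethylcyclohexane-1,2,4-triol
Conditions: K2CO3 (0.2 equiv), MeOH, rt
Reagents that add atoms: none
Why: Base-catalysed methanolysis of the alkynylsilane unmasks the terminal alkyne and leaves the triol untouched.

**Step 8**
Reactants: 12 ethyl acetoacetate
Product: 13 ethyl (E)-3-{[(trifluoromethyl)sulfonyl]oxy}but-2-enoate
Conditions: Tf2O, Me4NOH (aq), hexanes, 5–10 °C
Reagents that add atoms: trifluoromethanesulfonic anhydride, O=S(=O)(OS(=O)(=O)C(F)(F)F)C(F)(F)F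
Why: Two-phase O-triflation of the β-keto ester enolate: the non-coordinating tetramethylammonium ion favours the open enolate with the two oxygens anti, so the triflate should form trans to the ester (E), the geometry needed for C9=C10.

**Step 9**
Reactants: 11 terminal alkyne triol; 13 (E)-enol triflate
Product: 14 ethyl (E)-3-methyl-5-[(1S,2S,4S)-1,2,4-trihydroxy-2,6,6-trimethylcyclohexyl]pent-2-en-4-ynoate
Conditions: PdCl2(PPh3)2 (3 mol %), CuI (6 mol %), Et3N, THF, rt, degassed
Reagents that add atoms: none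
Why: Sonogashira coupling forms C8–C9 with retention of the triflate geometry; a tertiary amine is used so that no enamine forms from the β-triflyloxy enoate, and free hydroxyls are tolerated.

**Step 10**
Reactants: 14 enyne ester
Product: 15 (1R,2S,4S)-1-[(1E,3E)-5-hydroxy-3-methylpenta-1,3-dien-1-yl]-2,6,6-trimethylcyclohexane-1,2,4-triol
Conditions: NaAlH2(OCH2CH2OCH3)2 (Red-Al, 7 equiv), THF, 0 °C → rt; aq. Rochelle salt
Reagents that add atoms: none
Why: Ester reduction followed by alkoxide-directed trans-hydroalumination of the propargylic alkyne: hydride and aluminium add anti across C7≡C8 from the ring alkoxyaluminate and protonolysis of the vinylalane gives the E alkene, with C9=C10 untouched (the descriptor at C6 changes only through priority rules).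

**Step 11**
Reactants: 15 dienyl tetraol
Product: 17 {(2E,4E)-3-methyl-5-[(1R,2S,4S)-1,2,4-trihydroxy-2,6,6-trimethylcyclohexyl]penta-2,4-dien-1-yl}triphenylphosphonium bromide, via allylic bromide 16 (not isolated)
Conditions: CBr4 (1.05 equiv), PPh3 (1.1 equiv), CH2Cl2, −30 °C; then PPh3 (1.5 equiv), rt
Reagents that add atoms: carbon tetrabromide, BrC(Br)(Br)Br; triphenylphosphine, c1ccc(cc1)P(c1ccccc1)c1ccccc1
Why: Appel bromination then SN2 quaternisation of PPh3: at −30 °C only the primary allylic hydroxyl should be activated (the tertiary hydroxyls are too hindered, the secondary C3 hydroxyl much slower), and the neutral medium spares the acid-labile C6 allylic carbinol.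

**Step 12**
Reactants: 18 (R)-α-ionone; 19 triethyl phosphonoacetate
Product: 20 ethyl (2E,4E)-3-methyl-5-[(R)-2,6,6-trimethylcyclohex-2-en-1-yl]penta-2,4-dienoate
Conditions: 19, NaH, THF, 0 °C; then 18, rt → 50 °C
Reagents that add atoms: none
Why: Horner–Wadsworth–Emmons olefination of the methyl ketone with the preformed sodium phosphonate (no free hydride or alkoxide, so C6' is not deprotonated) should favour the 9'E ester, the minor 9'Z isomer being removed by chromatography.

**Step 13**
Reactants: 20 ethyl (R)-α-ionylideneacetate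
Product: 21 ethyl (2E,4E)-3-methyl-5-[(R)-2,6,6-trimethyl-4-oxocyclohex-2-en-1-yl]penta-2,4-dienoate
Conditions: t-BuOOH (70% aq, 5 equiv), dirhodium tetrakis(caprolactamate), Rh2(C6H10NO)4 (1 mol %), ClCH2CH2Cl, 40 °C
Reagents that add atoms: tert-butyl hydroperoxide, CC(C)(C)OO
Why: Catalytic allylic C–H oxidation by tert-butylperoxy radicals converts the only allylic methylene (C3') to the enone, the C6' hydrogen being shielded by the gem-dimethyl group, the C5' methyl and the side chain, and the base-free medium keeps C6' from epimerising.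

**Step 14**
Reactants: 21 ring enone ester
Product: 22 ethyl (2E,4E)-5-[(1R,4R)-4-hydroxy-2,6,6-trimethylcyclohex-2-en-1-yl]-3-methylpenta-2,4-dienoate
Conditions: LiBH(s-Bu)3 (1.05 equiv), THF, −78 °C
Reagents that add atoms: none
Why: 1,2-Reduction of the β,β-disubstituted enone by a bulky trialkylborohydride: in the half-chair that keeps the C6' side chain pseudoaxial, the axial C1' methyl covers one face of the C3' carbonyl, so hydride should enter syn to the side chain and leave the hydroxyl trans to it (3'R); any cis epimer is removed by chromatography.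

**Step 15**
Reactants: 22 trans hydroxy ester
Product: 23 ethyl (2E,4E)-5-{(1R,4R)-4-[(tert-butyldimethylsilyl)oxy]-2,6,6-trimethylcyclohex-2-en-1-yl}-3-methylpenta-2,4-dienoate
Conditions: TBSCl, imidazole, DMF, rt
Reagents that add atoms: tert-butyldimethylsilyl chloride, CC(C)(C)[Si](C)(C)Cl
Why: Silylation masks the allylic C3' hydroxyl so that the later bromination can act only at the primary position.

**Step 16**
Reactants: 23 silyl-protected ester
Product: 24 (2E,4E)-5-{(1R,4R)-4-[(tert-butyldimethylsilyl)oxy]-2,6,6-trimethylcyclohex-2-en-1-yl}-3-methylpenta-2,4-dien-1-ol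
Conditions: i-Bu2AlH (2.5 equiv), CH2Cl2, −78 °C; aq. Rochelle salt
Reagents that add atoms: none
Why: 1,2-Reduction of the conjugated ester by the aluminium hydride gives the allylic alcohol without touching the diene or the silyl ether.

**Step 17**
Reactants: 24 ε C15 allylic alcohol
Product: 26 [(2E,4E)-5-{(1R,4R)-4-[(tert-butyldimethylsilyl)oxy]-2,6,6-trimethylcyclohex-2-en-1-yl}-3-methylpenta-2,4-dien-1-yl]triphenylphosphonium bromide, via allylic bromide 25 (not isolated)
Conditions: CBr4 (1.1 equiv), PPh3 (1.1 equiv), CH2Cl2, −30 °C; then PPh3 (1.5 equiv), rt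
Reagents that add atoms: carbon tetrabromide, BrC(Br)(Br)Br; triphenylphosphine, c1ccc(cc1)P(c1ccccc1)c1ccccc1
Why: Appel bromination and SN2 quaternisation under neutral conditions give the phosphonium salt without ionising the allylic C3' oxygen, which acid-based salt formation would endanger.

**Step 18**
Reactants: 26 ε C15 phosphonium bromide; 27 (2E,4E,6E)-2,7-dimethylocta-2,4,6-trienedial
Product: 28 (2E,4E,6E,8E,10E,12E)-13-{(1R,4R)-4-[(tert-butyldimethylsilyl)oxy]-2,6,6-trimethylcyclohex-2-en-1-yl}-2,7,11-trimethyltrideca-2,4,6,8,10,12-hexaenal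
Conditions: 27 (3 equiv), NaOMe, MeOH/CH2Cl2, −10 °C → rt; then n-heptane, reflux
Reagents that add atoms: none
Why: Wittig olefination: with the symmetrical dialdehyde in excess the semi-stabilised ylide should condense once, the C25 aldehyde formed being less electrophilic, and the hindered 11'Z isomer of the new C11'=C12' bond reverts to E on heating.

**Step 19**
Reactants: 28 ε C25 aldehyde; 17 triol C15 phosphonium bromide
Product: 29 3'-O-(tert-butyldimethylsilyl) ether of (3S,5S,6R,3'R,6'R)-5,6-dihydro-β,ε-carotene-3,5,6,3'-tetrol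
Conditions: 17 (1.3 equiv), 1,2-epoxybutane, EtOH, reflux
Reagents that add atoms: none
Why: Wittig olefination in which 1,2-epoxybutane scavenges HBr, so the three free hydroxyls need no protection; the new C11=C12 bond forms as an E/Z mixture whose hindered Z isomer should isomerise to all-E at reflux.

**Step 20**
Reactants: 29 silyl-protected tetrol
Product: 30 5,6-dihydroxylutein, (3S,5S,6R,3'R,6'R)-5,6-dihydro-β,ε-carotene-3,5,6,3'-tetrol
Conditions: Bu4NF, THF, rt
Reagents that add atoms: none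
Why: Fluoride cleavage of the one silyl ether releases the C3' hydroxyl under non-acidic conditions that the polyene, the allylic C3' carbinol and the C6 carbinol tolerate.

**Compound list**

1 | ketoisophorone (2,6,6-trimethylcyclohex-2-ene-1,4-dione) | CC1=CC(=O)CC(C)(C)C1=O | starting material
2 | (6R)-levodione, (R)-2,2,6-trimethylcyclohexane-1,4-dione | CC1(C)CC(=O)C[C@@H](C)C1=O | intermediate
3 | (4R,6R)-4-hydroxy-2,2,6-trimethylcyclohexanone (actinol) | CC1(C)C[C@H](O)C[C@@H](C)C1=O | intermediate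
4 | (4R,6R)-4-[(tert-butyldimethylsilyl)oxy]-2,2,6-trimethylcyclohexanone | CC1(C)C[C@H](O[Si](C)(C)C(C)(C)C)C[C@@H](C)C1=O | intermediate
5 | (R)-4-[(tert-butyldimethylsilyl)oxy]-2,6,6-trimethylcyclohex-1-en-1-yl trifluoromethanesulfonate | CC1=C(OS(=O)(=O)C(F)(F)F)C(C)(C)C[C@H](O[Si](C)(C)C(C)(C)C)C1 | intermediate
6 | ethynyltrimethylsilane | C[Si](C)(C)C#C | starting material
7 | (R)-tert-butyldimethyl({3,5,5-trimethyl-4-[(trimethylsilyl)ethynyl]cyclohex-3-en-1-yl}oxy)silane | C[Si](C)(C)C#CC1=C(C)C[C@@H](O[Si](C)(C)C(C)(C)C)CC1(C)C | intermediate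
8 | (R)-3,5,5-trimethyl-4-[(trimethylsilyl)ethynyl]cyclohex-3-en-1-ol | C[Si](C)(C)C#CC1=C(C)C[C@@H](O)CC1(C)C | intermediate
9 | cyclic C5,C6-osmate ester of 10 (dioxo, hexavalent osmium, chelated by TMEDA) | C[Si](C)(C)C#C[C@@]1(O2)C(C)(C)C[C@H](O)C[C@]1(C)O[Os-2]23(=O)(=O)[N+](C)(C)CC[N+]3(C)C | intermediate
10 | (1S,2S,4S)-2,6,6-trimethyl-1-[(trimethylsilyl)ethynyl]cyclohexane-1,2,4-triol | C[Si](C)(C)C#C[C@@]1(O)C(C)(C)C[C@H](O)C[C@]1(C)O | intermediate
11 | (1S,2S,4S)-1-ethynyl-2,6,6-trimethylcyclohexane-1,2,4-triol | C#C[C@@]1(O)C(C)(C)C[C@H](O)C[C@]1(C)O | intermediate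
12 | ethyl acetoacetate | CCOC(=O)CC(C)=O | starting material
13 | ethyl (E)-3-{[(trifluoromethyl)sulfonyl]oxy}but-2-enoate | CCOC(=O)/C=C(\C)OS(=O)(=O)C(F)(F)F | intermediate
14 | ethyl (E)-3-methyl-5-[(1S,2S,4S)-1,2,4-trihydroxy-2,6,6-trimethylcyclohexyl]pent-2-en-4-ynoate | CCOC(=O)/C=C(\C)C#C[C@@]1(O)C(C)(C)C[C@H](O)C[C@]1(C)O | intermediate
15 | (1R,2S,4S)-1-[(1E,3E)-5-hydroxy-3-methylpenta-1,3-dien-1-yl]-2,6,6-trimethylcyclohexane-1,2,4-triol | OC/C=C(C)/C=C/[C@@]1(O)C(C)(C)C[C@H](O)C[C@]1(C)O | intermediate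
16 | (1R,2S,4S)-1-[(1E,3E)-5-bromo-3-methylpenta-1,3-dien-1-yl]-2,6,6-trimethylcyclohexane-1,2,4-triol | BrC/C=C(C)/C=C/[C@@]1(O)C(C)(C)C[C@H](O)C[C@]1(C)O | intermediate
17 | {(2E,4E)-3-methyl-5-[(1R,2S,4S)-1,2,4-trihydroxy-2,6,6-trimethylcyclohexyl]penta-2,4-dien-1-yl}triphenylphosphonium bromide | c1ccccc1[P+](c1ccccc1)(c1ccccc1)C/C=C(C)/C=C/[C@@]1(O)C(C)(C)C[C@H](O)C[C@]1(C)O.[Br-] | intermediate
18 | (R)-α-ionone | CC(=O)/C=C/[C@H]1C(C)=CCCC1(C)C | starting material
19 | triethyl phosphonoacetate | CCOC(=O)CP(=O)(OCC)OCC | starting material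
20 | ethyl (2E,4E)-3-methyl-5-[(R)-2,6,6-trimethylcyclohex-2-en-1-yl]penta-2,4-dienoate | CCOC(=O)/C=C(C)/C=C/[C@H]1C(C)=CCCC1(C)C | intermediate
21 | ethyl (2E,4E)-3-methyl-5-[(R)-2,6,6-trimethyl-4-oxocyclohex-2-en-1-yl]penta-2,4-dienoate | CCOC(=O)/C=C(C)/C=C/[C@H]1C(C)=CC(=O)CC1(C)C | intermediate
22 | ethyl (2E,4E)-5-[(1R,4R)-4-hydroxy-2,6,6-trimethylcyclohex-2-en-1-yl]-3-methylpenta-2,4-dienoate | CCOC(=O)/C=C(C)/C=C/[C@H]1C(C)=C[C@H](O)CC1(C)C | intermediate
23 | ethyl (2E,4E)-5-{(1R,4R)-4-[(tert-butyldimethylsilyl)oxy]-2,6,6-trimethylcyclohex-2-en-1-yl}-3-methylpenta-2,4-dienoate | CCOC(=O)/C=C(C)/C=C/[C@H]1C(C)=C[C@H](O[Si](C)(C)C(C)(C)C)CC1(C)C | intermediate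
24 | (2E,4E)-5-{(1R,4R)-4-[(tert-butyldimethylsilyl)oxy]-2,6,6-trimethylcyclohex-2-en-1-yl}-3-methylpenta-2,4-dien-1-ol | OC/C=C(C)/C=C/[C@H]1C(C)=C[C@H](O[Si](C)(C)C(C)(C)C)CC1(C)C | intermediate
25 | {[(1R,4R)-4-[(1E,3E)-5-bromo-3-methylpenta-1,3-dien-1-yl]-3,5,5-trimethylcyclohex-2-en-1-yl]oxy}(tert-butyl)dimethylsilane | BrC/C=C(C)/C=C/[C@H]1C(C)=C[C@H](O[Si](C)(C)C(C)(C)C)CC1(C)C | intermediate
26 | [(2E,4E)-5-{(1R,4R)-4-[(tert-butyldimethylsilyl)oxy]-2,6,6-trimethylcyclohex-2-en-1-yl}-3-methylpenta-2,4-dien-1-yl]triphenylphosphonium bromide | c1ccccc1[P+](c1ccccc1)(c1ccccc1)C/C=C(C)/C=C/[C@H]1C(C)=C[C@H](O[Si](C)(C)C(C)(C)C)CC1(C)C.[Br-] | intermediate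
27 | (2E,4E,6E)-2,7-dimethylocta-2,4,6-trienedial | O=C/C(C)=C/C=C/C=C(C)/C=O | starting material
28 | (2E,4E,6E,8E,10E,12E)-13-{(1R,4R)-4-[(tert-butyldimethylsilyl)oxy]-2,6,6-trimethylcyclohex-2-en-1-yl}-2,7,11-trimethyltrideca-2,4,6,8,10,12-hexaenal | CC1=C[C@H](O[Si](C)(C)C(C)(C)C)CC(C)(C)[C@H]1/C=C/C(C)=C/C=C/C(C)=C/C=C/C=C(C)/C=O | intermediate
29 | 3'-O-(tert-butyldimethylsilyl) ether of (3S,5S,6R,3'R,6'R)-5,6-dihydro-β,ε-carotene-3,5,6,3'-tetrol | CC1=C[C@H](O[Si](C)(C)C(C)(C)C)CC(C)(C)[C@H]1/C=C/C(C)=C/C=C/C(C)=C/C=C/C=C(C)/C=C/C=C(C)/C=C/[C@@]1(O)C(C)(C)C[C@H](O)C[C@]1(C)O | intermediate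
30 | 5,6-dihydroxylutein, (3S,5S,6R,3'R,6'R)-5,6-dihydro-β,ε-carotene-3,5,6,3'-tetrol | CC1=C[C@H](O)CC(C)(C)[C@H]1/C=C/C(C)=C/C=C/C(C)=C/C=C/C=C(C)/C=C/C=C(C)/C=C/[C@@]1(O)C(C)(C)C[C@H](O)C[C@]1(C)O | target

**Step count**

Total: 20 steps. Longest linear sequence: 12 steps (1–7, 9–11, 19, 20, from ketoisophorone). The ε branch is 9 steps (12–20) and the enol triflate branch is 1 step (8).

**Steps most likely to fail**

1. Step 6. The tetrasubstituted C5=C6 alkene is hindered and made less nucleophilic by conjugation to the alkyne, so osmylation may be slow, may attack the alkyne, or may show weak facial bias. The fallback sets out from 5 and moves the osmylation to an alkene without the alkyne. Methoxycarbonylation of 5 (Pd(OAc)2, 1,1'-bis(diphenylphosphino)ferrocene, CO, MeOH, Et3N, DMF) gives methyl (R)-4-[(tert-butyldimethylsilyl)oxy]-2,6,6-trimethylcyclohex-1-ene-1-carboxylate F1. Reduction with i-Bu2AlH gives (R)-{4-[(tert-butyldimethylsilyl)oxy]-2,6,6-trimethylcyclohex-1-en-1-yl}methanol F2, and acid methanolysis frees (R)-4-(hydroxymethyl)-3,5,5-trimethylcyclohex-3-en-1-ol F3. Its electron-rich allylic-alcohol alkene is dihydroxylated (OsO4 cat./N-methylmorpholine N-oxide, or OsO4–TMEDA) on the same face for the same steric and hydrogen-bond reasons, giving (1S,2S,4S)-1-(hydroxymethyl)-2,6,6-trimethylcyclohexane-1,2,4-triol F4. TEMPO/PhI(OAc)2 oxidises only the primary alcohol to (1R,2S,4S)-1,2,4-trihydroxy-2,6,6-trimethylcyclohexane-1-carbaldehyde F5. Ohira–Bestmann homologation (dimethyl (1-diazo-2-oxopropyl)phosphonate, K2CO3, MeOH, 0 °C, kept cold to slow any acyloin shift) turns the aldehyde into the terminal alkyne and comes back to the route at 11.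

2. Step 14. Hydride may be delivered to the other face of the C3' carbonyl, giving mainly the cis (3'S) alcohol. The fallback sets out from 21 and inverts the carbinol instead of relying on substrate control. The cis alcohol ethyl (2E,4E)-5-[(1R,4S)-4-hydroxy-2,6,6-trimethylcyclohex-2-en-1-yl]-3-methylpenta-2,4-dienoate F6 (from the same reduction, or from NaBH4/CeCl3) is subjected to Mitsunobu inversion with benzoic acid (PPh3, diisopropyl azodicarboxylate, THF, 0 °C). This gives (1R,4R)-4-[(1E,3E)-5-ethoxy-3-methyl-5-oxopenta-1,3-dien-1-yl]-3,5,5-trimethylcyclohex-2-en-1-yl benzoate F7, and ethanolysis (NaOEt, EtOH, 0 °C) comes back to the route at 22.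

3. Step 11. Activation may be unselective among four hydroxyls, or the polyhydroxylated dienyl bromide and its salt may ionise at C6 or lose the C9=C10 geometry. The fallback reverses the polarity of the last olefination. It sets out from 15, which MnO2 (CH2Cl2, rt) oxidises only at the primary allylic alcohol to (2E,4E)-3-methyl-5-[(1R,2S,4S)-1,2,4-trihydroxy-2,6,6-trimethylcyclohexyl]penta-2,4-dienal F8. From 28, NaBH4 (MeOH/THF, 0 °C) gives (2E,4E,6E,8E,10E,12E)-13-{(1R,4R)-4-[(tert-butyldimethylsilyl)oxy]-2,6,6-trimethylcyclohex-2-en-1-yl}-2,7,11-trimethyltrideca-2,4,6,8,10,12-hexaen-1-ol F9. Treatment with CBr4/PPh3 and then more PPh3 passes through the C25 allylic bromide F10 to the C25 triphenylphosphonium bromide F11, with only a silyl ether present. Wittig reaction of F11 with F8 (1,2-epoxybutane, EtOH, reflux) forms C11=C12 and comes back to the route at 29.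

**Further compounds**

F1 | step 6 | methyl (R)-4-[(tert-butyldimethylsilyl)oxy]-2,6,6-trimethylcyclohex-1-ene-1-carboxylate | COC(=O)C1=C(C)C[C@@H](O[Si](C)(C)C(C)(C)C)CC1(C)C
F2 | step 6 | (R)-{4-[(tert-butyldimethylsilyl)oxy]-2,6,6-trimethylcyclohex-1-en-1-yl}methanol | OCC1=C(C)C[C@@H](O[Si](C)(C)C(C)(C)C)CC1(C)C
F3 | step 6 | (R)-4-(hydroxymethyl)-3,5,5-trimethylcyclohex-3-en-1-ol | OCC1=C(C)C[C@@H](O)CC1(C)C
F4 | step 6 | (1S,2S,4S)-1-(hydroxymethyl)-2,6,6-trimethylcyclohexane-1,2,4-triol | OC[C@@]1(O)C(C)(C)C[C@H](O)C[C@]1(C)O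
F5 | step 6 | (1R,2S,4S)-1,2,4-trihydroxy-2,6,6-trimethylcyclohexane-1-carbaldehyde | O=C[C@@]1(O)C(C)(C)C[C@H](O)C[C@]1(C)O
F6 | step 14 | ethyl (2E,4E)-5-[(1R,4S)-4-hydroxy-2,6,6-trimethylcyclohex-2-en-1-yl]-3-methylpenta-2,4-dienoate | CCOC(=O)/C=C(C)/C=C/[C@H]1C(C)=C[C@@H](O)CC1(C)C
F7 | step 14 | (1R,4R)-4-[(1E,3E)-5-ethoxy-3-methyl-5-oxopenta-1,3-dien-1-yl]-3,5,5-trimethylcyclohex-2-en-1-yl benzoate | CCOC(=O)/C=C(C)/C=C/[C@H]1C(C)=C[C@H](OC(=O)c2ccccc2)CC1(C)C
F8 | step 11 | (2E,4E)-3-methyl-5-[(1R,2S,4S)-1,2,4-trihydroxy-2,6,6-trimethylcyclohexyl]penta-2,4-dienal | O=C/C=C(C)/C=C/[C@@]1(O)C(C)(C)C[C@H](O)C[C@]1(C)O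
F9 | step 11 | (2E,4E,6E,8E,10E,12E)-13-{(1R,4R)-4-[(tert-butyldimethylsilyl)oxy]-2,6,6-trimethylcyclohex-2-en-1-yl}-2,7,11-trimethyltrideca-2,4,6,8,10,12-hexaen-1-ol | CC1=C[C@H](O[Si](C)(C)C(C)(C)C)CC(C)(C)[C@H]1/C=C/C(C)=C/C=C/C(C)=C/C=C/C=C(C)/CO
F10 | step 11 | C25 allylic bromide corresponding to F9 (bromine in place of the hydroxyl) | CC1=C[C@H](O[Si](C)(C)C(C)(C)C)CC(C)(C)[C@H]1/C=C/C(C)=C/C=C/C(C)=C/C=C/C=C(C)/CBr
F11 | step 11 | C25 triphenylphosphonium bromide corresponding to F9 | CC1=C[C@H](O[Si](C)(C)C(C)(C)C)CC(C)(C)[C@H]1/C=C/C(C)=C/C=C/C(C)=C/C=C/C=C(C)/C[P+](c2ccccc2)(c2ccccc2)c2ccccc2.[Br-]
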